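## Analysis of the target

The target 21 is a 2,4,6-trisubstituted tetrahydropyran (O1, C2–C6). Ring A (3,4-dihydroxy-5-methoxyphenyl) sits directly on C2, and ring B (4-hydroxyphenyl) is tied to C6 through the two-carbon link C7–C8. The three stereocentres C2 (S), C4 (R) and C6 (S) lie on one face of the ring, so in the chair all three substituents are equatorial. Read as an open chain, the oxygens on C2 and C4 are 1,3-anti. The sensitive parts are the catechol of ring A, which oxidises in air and base, and the C2–O1 bond, a benzylic ether para to a phenol that can ionise in acid or be cut by forcing hydrogenolysis. All phenols are therefore carried as benzyl ethers and freed last under neutral conditions. The difficulty is a 1,3,5-stereotriad whose members are separated by CH2 groups, to be set without passing through a cation at C2. The strategy rests on the C6–C7–C8 unit: C8 is benzylic to ring B and can be carried as an aryl ketone, which makes C6 the β-carbon of an aryl vinyl ketone bound to O1. A radical at C5 can add there, forming C5–C6, closing the ring and setting C6 in one step under the control of C2 and C4.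

## Retrosynthetic reasoning

**21 from 20 (three O–CH2Ph bonds and C8–O).** The last operation cleaves only benzylic C–O bonds under neutral conditions: the three phenol ethers and the benzylic acetate at C8. C8 bears oxygen only because it was the acceptor carbonyl. Letting it leave in the hydrogenolysis that frees the phenols saves a separate deoxygenation and keeps the catechol masked until the last flask. The cyclic benzylic ether C2–O1 must survive, which is plausible because an ester is a far better leaving group than the ring alkoxide.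

**20 from 19, 19 from 18, 18 from 17 (changes at C4 and C8).** No skeletal bond is cut. The C4 silyl ether is removed, the C8 acetate goes back to carbinol 18, and that to ketone 17. Desilylation is done while the phenols are still benzylated, so that no basic desilylating agent meets a free catechol.

**17 from 16 (C5–C6, the key disconnection).** C5–C6 is the ring bond that the C8 carbonyl activates from a distance: with C6=C7 conjugated to it, C6 is an electron-poor radical acceptor and C5 needs only a halogen. The cut leaves C2–C5 and O1 as the tether, so both existing stereocentres sit in the forming ring and can direct C6 through a chair. Cutting O1–C6 or O1–C2 instead would mean an ionic closure in base or acid, exposing a β-alkoxy ketone or the C2 benzylic ether to equilibration. The forward step must close the six-membered ring faster than the radical is reduced and place the new substituent cis to the other two.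

**16 from 15, and 15 from 11 and 14 (C5–I, then O1–C6).** Iodide 16 comes from chloride 15. Cutting the enol ether bond O1–C6 of 15 gives alcohol 11 and ynone 14, so one conjugate addition installs the whole acceptor together with ring B and C7–C8. The halogen exchange follows the addition so that a nucleophilic oxygen and a primary iodide never share a molecule, which would invite closure to a five-membered cyclic ether.

**14 from 13, 13 from 12 (C7–C8).** The ynone comes from aldehyde 12 by addition of an ethynyl nucleophile and oxidation of carbinol 13.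

**11 from 10 (C2–H).** The C2 carbinol goes back to aryl ketone 10. An aryl alkyl ketone is an ideal substrate for catalyst-controlled reduction. Catalyst control is needed because the C2/C4 relationship is 1,3-anti and the C4 oxygen is silylated, so neither chelation nor internal hydride delivery is available.

**10 from 4 and 7 (ring A–C2).** Cutting the aryl–carbonyl bond gives aryllithium 8, made from bromide 4, and Weinreb amide 7. The chelated adduct 9 ensures a single addition.

**7 from 6 and 5; 4 from 3 and 1.** C4 is bought: chlorohydrin ester 5 already has the C4 oxygen in the right configuration, the ester for the amide, and the chloride that becomes the radical precursor. Silylation gives 6 and amidation gives 7. In aldehyde 1 the bromine marks the future attachment carbon (para to one oxygen, meta to the methoxy group). Exchanging the formyl group for hydroxyl through formate 2 gives catechol 3, and benzylation gives 4.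

## Alternatives that were turned down

**Alternative 1:** Dithiane linchpin at C4.
- **Disconnection:** both bonds to C4 (C3–C4 and C4–C5) are cut. C4 becomes the carbon of the silyl dithiane A4, used twice as an acyl anion, and the halves become the alkyl epoxide A2 (C5–C8 with ring B) and the aryl oxirane A3 (C2–C3 with ring A).
- **Forward key step:** metallated A4 opens A2 at its CH2 terminus. A 1,4-shift of silicon from carbon to the new alkoxide regenerates the carbanion, which opens A3 at its CH2 terminus and gives A1 in one flask.
- **For:** it is the most convergent of the four plans. Two C–C bonds form in one operation, both carbinol configurations come with the epoxides, and C4 is masked at the ketone level.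
- **Against:** A1 is still an open chain with oxygen on both C2 and C6, one more than the ring needs.
  - Displacement at C6 inverts it, so the enantiomer of A2 and a hindered secondary substitution would be needed.
  - Ionisation at C2 discards the configuration paid for in A3.
  - A3 is an electron-rich styrene oxide, prone to attack at its benzylic carbon and to rearrangement.
  - The thioketal must then be removed beside three electron-rich arenes and the 4-ketone reduced selectively.
- **Comparison:** the alternative is stronger on convergence and on bonds per step. The chosen route closes the ring and sets C6 in the same step and takes C4 from a chiral-pool reagent, so only functional group removal follows ketone 17. With two separately made enantiopure epoxides, the alternative is unlikely to be shorter.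

**Alternative 2:** Oxidative quinone methide cyclisation.
- **Disconnection:** O1–C2, opening the ring to the anti-diol A5, whose ring A has a free para hydroxyl.
- **Forward key step:** a mild oxidant (a silver oxide or a high-potential quinone) converts A5 into the para-quinone methide at the ring A benzylic carbon. The C6 hydroxyl adds to it in a 6-exo closure and gives A6.
- **For:** it is the shortest plan on paper and is stronger than the chosen route on step economy.
  - Both carbinols of A5 can be set together by asymmetric reduction chemistry.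
  - No oxygen has to be removed from C8.
  - A6 is one hydrogenolysis from 21.
  - Addition to the quinone methide is reversible, so C2 should settle all-equatorial.
- **Against:**
  - A quinone methide with hydrogens on the adjacent carbon (C3) tautomerises easily to a para-hydroxystyrene, dimerises and captures external nucleophiles, and these paths compete with the closure.
  - A6 is itself a para-hydroxybenzyl ether and can be oxidised again at C2.
  - Quinone oxidants also attack benzyl ethers and the benzylic position of ring B.
  - Freeing only the para hydroxyl of ring A needs a regioselective protection sequence.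
- **Comparison:** the chosen route is several steps longer. In exchange its ring closure is an irreversible C–C bond formation on a fully protected substrate with kinetic chair control, and its failure modes can be managed by concentration and addition rate.

**Alternative 3:** Petasis–Ferrier rearrangement.
- **Disconnection:** C2–C3, with a temporary acetal bond to C2 holding the fragments. The retron is the tetrahydropyran-4-one A8, derived from the cis enol acetal A7.
- **Forward key step:** an alkylaluminium chloride ionises the acetal of A7 at the enol ether oxygen. The aluminium enolate recloses on the aryl-stabilised oxocarbenium ion through a chair, forming C2–C3 and giving A8.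
- **For:**
  - It joins an aromatic aldehyde fragment and a β-hydroxy acid fragment convergently.
  - Only the C6 carbinol needs asymmetric synthesis.
  - Its 2,6-cis control is as dependable as that of the radical closure.
  - The donor groups of ring A help the ionisation.
  - C8 needs no deoxygenation, so the step count would be equal or slightly lower.
- **Against:**
  - C4 emerges as a ketone, so its configuration rests on a late hydride reduction; the equatorial alcohol is expected but not assured.
  - A titanium-based methylenation and a strong Lewis acid must be used beside two adjacent benzyl ethers and an easily ionised benzylic acetal, where debenzylation or fragmentation can compete.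
- **Comparison:** on 2,6-cis control the two plans are equal, and the alternative avoids the C8 oxygen. The chosen route offers a C4 centre carried unchanged from a chiral-pool reagent and a neutral, non-Lewis-acidic ring closure.

Key step: step 11

Remark on the chemistry: compounds 1, 5 and 12 are taken as commercial. Atom numbers O1 and C2–C8 are those of the target. The descriptor of the ring carbon carrying the side chain switches between R and S along the route only because substituent priorities change; the ring stays all-cis. Carbinol 18 and acetates 19 and 20 are carried as both C8 epimers, since that centre is removed in step 15.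

## Route

Step 1
Reactants: 1 5-bromo-2-hydroxy-3-methoxybenzaldehyde
Product: 3 5-bromo-3-methoxybenzene-1,2-diol, via 5-bromo-2-hydroxy-3-methoxyphenyl formate 2 (not isolated)
Conditions: 30% H2O2, NaOH, H2O–THF, 0 °C → rt, N2; then HCl
Reagents that add atoms: hydrogen peroxide, OO
Why: Dakin oxidation: hydroperoxide adds to the aldehyde, the electron-rich ortho-hydroxyaryl group migrates to oxygen, and formate 2 is saponified in the same basic medium; air is excluded to protect the catechol.

Step 2
Reactants: 3 5-bromo-3-methoxybenzene-1,2-diol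
Product: 4 1,2-bis(benzyloxy)-5-bromo-3-methoxybenzene
Conditions: BnBr, K2CO3, DMF, 60 °C, N2
Reagents that add atoms: benzyl bromide, BrCc1ccccc1
Why: Williamson etherification of both phenols; the benzyl ethers tolerate organolithium, borane, tin hydride and fluoride and leave together in step 15.

Step 3
Reactants: 5 ethyl (S)-4-chloro-3-hydroxybutanoate
Product: 6 ethyl (S)-3-[(tert-butyldimethylsilyl)oxy]-4-chlorobutanoate
Conditions: TBSCl, imidazole, DMF, rt
Reagents that add atoms: tert-butyldimethylsilyl chloride, CC(C)(C)[Si](C)(C)Cl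
Why: Imidazole-promoted silylation occurs at oxygen only, so the future C4 centre is carried over unchanged; the silyl ether also blocks epoxide formation from the chlorohydrin in the basic steps that follow.

Step 4
Reactants: 6 ethyl (S)-3-[(tert-butyldimethylsilyl)oxy]-4-chlorobutanoate
Product: 7 (S)-3-[(tert-butyldimethylsilyl)oxy]-4-chloro-N-methoxy-N-methylbutanamide
Conditions: MeNH(OMe)·HCl, iPrMgCl, THF, −20 → 0 °C
Reagents that add atoms: N,O-dimethylhydroxylamine hydrochloride, Cl.CNOC
Why: Direct conversion of an ester into its Weinreb amide by the chloromagnesium amide formed in the flask; at this temperature neither the primary chloride nor the β-silyloxy group should be attacked.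

Step 5
Reactants: 4 1,2-bis(benzyloxy)-5-bromo-3-methoxybenzene; 7 (S)-3-[(tert-butyldimethylsilyl)oxy]-4-chloro-N-methoxy-N-methylbutanamide
Product: 10 (S)-1-[3,4-bis(benzyloxy)-5-methoxyphenyl]-3-[(tert-butyldimethylsilyl)oxy]-4-chlorobutan-1-one, via [3,4-bis(benzyloxy)-5-methoxyphenyl]lithium 8 (not isolated), via lithium N-methoxy-N-methyl hemiaminal adduct 9 (not isolated)
Conditions: 4, n-BuLi, THF, −78 °C; then 7, −78 → −40 °C; aq. NH4Cl
Reagents that add atoms: none
Why: Bromine–lithium exchange is much faster than attack on the benzyl ethers at −78 °C, and the Weinreb amide holds the aryl adduct as chelate 9 until quench, so a single addition is expected; the primary chloride is inert to the aryllithium at this temperature.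

Step 6
Reactants: 10 (S)-1-[3,4-bis(benzyloxy)-5-methoxyphenyl]-3-[(tert-butyldimethylsilyl)oxy]-4-chlorobutan-1-one
Product: 11 (1S,3S)-1-[3,4-bis(benzyloxy)-5-methoxyphenyl]-3-[(tert-butyldimethylsilyl)oxy]-4-chlorobutan-1-ol
Conditions: (R)-Me-CBS [(3aR)-1-methyl-3,3-diphenyltetrahydro-1H,3H-pyrrolo[1,2-c][1,3,2]oxazaborole, C18H20BNO] (20 mol%), BH3·SMe2, THF, −20 °C; MeOH
Reagents that add atoms: none
Why: Corey–Bakshi–Shibata reduction: the oxazaborolidine–borane complex binds the ketone with the aryl group as the large substituent and delivers hydride to one face. The (R) catalyst should give the (S) carbinol (C2 of the target), so the 1,3-anti relationship to C4 is set by the reagent and not by the remote silyloxy centre.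

Step 7
Reactants: 12 4-(benzyloxy)benzaldehyde
Product: 13 1-[4-(benzyloxy)phenyl]prop-2-yn-1-ol (racemic)
Conditions: HC≡CMgBr, THF, 0 °C; aq. NH4Cl
Reagents that add atoms: ethynylmagnesium bromide, C#C[Mg]Br
Why: 1,2-Addition of an alkynyl Grignard reagent to an aromatic aldehyde; the carbinol is racemic, which does not matter because it is oxidised next.

Step 8
Reactants: 13 1-[4-(benzyloxy)phenyl]prop-2-yn-1-ol
Product: 14 1-[4-(benzyloxy)phenyl]prop-2-yn-1-one
Conditions: MnO2, CH2Cl2, rt
Reagents that add atoms: none
Why: MnO2 oxidises the doubly activated (benzylic and propargylic) alcohol under neutral conditions to the aryl ethynyl ketone.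

Step 9
Reactants: 11 (1S,3S)-1-[3,4-bis(benzyloxy)-5-methoxyphenyl]-3-[(tert-butyldimethylsilyl)oxy]-4-chlorobutan-1-ol; 14 1-[4-(benzyloxy)phenyl]prop-2-yn-1-one
Product: 15 (E)-1-[4-(benzyloxy)phenyl]-3-{[(1S,3S)-1-[3,4-bis(benzyloxy)-5-methoxyphenyl]-3-[(tert-butyldimethylsilyl)oxy]-4-chlorobutyl]oxy}prop-2-en-1-one
Conditions: DABCO (1,4-diazabicyclo[2.2.2]octane, 10 mol%), CH2Cl2, 0 °C → rt
Reagents that add atoms: none
Why: Amine-catalysed oxa-Michael addition of an alcohol to an activated alkyne: DABCO adds to 14, the zwitterion deprotonates 11, and the alkoxide adds at the alkyne terminus (future C6) to give the (E) β-alkoxy enone. The C2–O bond is not broken, so C2 keeps its configuration, and chloride is too poor a leaving group to be displaced by the transient alkoxide.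

Step 10
Reactants: 15 (E)-1-[4-(benzyloxy)phenyl]-3-{[(1S,3S)-1-[3,4-bis(benzyloxy)-5-methoxyphenyl]-3-[(tert-butyldimethylsilyl)oxy]-4-chlorobutyl]oxy}prop-2-en-1-one
Product: 16 (E)-1-[4-(benzyloxy)phenyl]-3-{[(1S,3S)-1-[3,4-bis(benzyloxy)-5-methoxyphenyl]-3-[(tert-butyldimethylsilyl)oxy]-4-iodobutyl]oxy}prop-2-en-1-one
Conditions: NaI, NaHCO3, 2-butanone, reflux, dark
Reagents that add atoms: sodium iodide, [Na+].[I-]
Why: Finkelstein exchange (SN2 at the primary carbon, driven by precipitation of NaCl); the vinylogous ester tolerates neutral iodide and NaHCO3 scavenges traces of HI. Any E/Z drift is harmless because both geometries lead through the same chair to the cis ring.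

Step 11
Reactants: 16 (E)-1-[4-(benzyloxy)phenyl]-3-{[(1S,3S)-1-[3,4-bis(benzyloxy)-5-methoxyphenyl]-3-[(tert-butyldimethylsilyl)oxy]-4-iodobutyl]oxy}prop-2-en-1-one
Product: 17 1-[4-(benzyloxy)phenyl]-2-[(2R,4R,6S)-6-[3,4-bis(benzyloxy)-5-methoxyphenyl]-4-[(tert-butyldimethylsilyl)oxy]oxan-2-yl]ethan-1-one (all-cis)
Conditions: Bu3SnH (slow addition by syringe pump), AIBN (2,2'-azobis(2-methylpropionitrile), cat.), benzene (0.01 M), 80 °C
Reagents that add atoms: none
Why: Bu3Sn•, started by AIBN, abstracts iodine from C5 of 16; the nucleophilic primary radical adds to the electron-poor β-carbon C6 of the vinylogous ester, and the α-keto radical at C7 takes hydrogen from Bu3SnH to give 17 and carry the chain. The closure is 6-exo-trig, forms C5–C6 and makes the tetrahydropyran O1/C2–C6. The closest known reaction type is the tin hydride-mediated 6-exo cyclisation of β-alkoxyacrylates and β-alkoxyvinyl ketones to cis-2,6-disubstituted tetrahydropyrans. The one new stereocentre, C6, is set by the substrate: in the chair-like transition state ring A on C2 and the silyloxy group on C4 are equatorial and the planar s-trans O1–C6=C7–C8=O unit is pseudo-equatorial, so the new side chain ends up equatorial and cis to both. Cyclisation must outrun hydrogen transfer to the C5 radical, which the low stannane concentration and the polarity-matched, ketone-activated acceptor should secure. 7-Endo attack at C7 is disfavoured because it would give a less stabilised α-alkoxy radical through a poorer trajectory. Iodine abstraction is fast enough that Bu3Sn• should not add to the aryl enone, and the only hydrogens within reach of a 1,5-shift are unactivated Si–CH3 ones, so translocation should not compete; C2 and C4 are untouched.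

Step 12
Reactants: 17 1-[4-(benzyloxy)phenyl]-2-[(2R,4R,6S)-6-[3,4-bis(benzyloxy)-5-methoxyphenyl]-4-[(tert-butyldimethylsilyl)oxy]oxan-2-yl]ethan-1-one
Product: 18 1-[4-(benzyloxy)phenyl]-2-[(2S,4R,6S)-6-[3,4-bis(benzyloxy)-5-methoxyphenyl]-4-[(tert-butyldimethylsilyl)oxy]oxan-2-yl]ethan-1-ol (all-cis ring, both C8 epimers)
Conditions: NaBH4, MeOH–THF, 0 °C
Reagents that add atoms: none
Why: Hydride addition to the aryl ketone; both C8 epimers are carried on, and the short, cold reduction leaves no time for base-mediated retro-oxa-Michael opening at C6.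

Step 13
Reactants: 18 1-[4-(benzyloxy)phenyl]-2-[(2S,4R,6S)-6-[3,4-bis(benzyloxy)-5-methoxyphenyl]-4-[(tert-butyldimethylsilyl)oxy]oxan-2-yl]ethan-1-ol
Product: 19 1-[4-(benzyloxy)phenyl]-2-[(2S,4R,6S)-6-[3,4-bis(benzyloxy)-5-methoxyphenyl]-4-[(tert-butyldimethylsilyl)oxy]oxan-2-yl]ethyl acetate (both C8 epimers)
Conditions: Ac2O, pyridine, DMAP (4-(dimethylamino)pyridine, cat.), CH2Cl2, rt
Reagents that add atoms: acetic anhydride, CC(=O)OC(C)=O
Why: DMAP-catalysed acylation of the secondary benzylic alcohol; the acetate turns the C8 oxygen into a leaving group for the final hydrogenolysis.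

Step 14
Reactants: 19 1-[4-(benzyloxy)phenyl]-2-[(2S,4R,6S)-6-[3,4-bis(benzyloxy)-5-methoxyphenyl]-4-[(tert-butyldimethylsilyl)oxy]oxan-2-yl]ethyl acetate
Product: 20 1-[4-(benzyloxy)phenyl]-2-[(2R,4R,6S)-6-[3,4-bis(benzyloxy)-5-methoxyphenyl]-4-hydroxyoxan-2-yl]ethyl acetate (both C8 epimers)
Conditions: Bu4NF, AcOH, THF, rt
Reagents that add atoms: none
Why: Fluoride cleaves the Si–O bond, so the C4–O bond and its configuration are untouched; AcOH buffering keeps the medium non-basic and should spare the acetate. Any elimination to the C7=C8 styrene would be harmless, since step 15 would saturate it to the same product.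

Step 15
Reactants: 20 1-[4-(benzyloxy)phenyl]-2-[(2R,4R,6S)-6-[3,4-bis(benzyloxy)-5-methoxyphenyl]-4-hydroxyoxan-2-yl]ethyl acetate
Product: 21 (2S,4R,6S)-2-(3,4-dihydroxy-5-methoxyphenyl)-6-[2-(4-hydroxyphenyl)ethyl]oxan-4-ol
Conditions: H2 (1 atm), 10% Pd/C, EtOAc–EtOH, rt
Reagents that add atoms: none
Why: Heterogeneous hydrogenolysis of three aryl benzyl ethers and of the benzylic C8–OAc bond, which the para oxygen of ring B activates (also through the quinone methide once that phenol is free). The cyclic C2–O1 ether has only an alkoxide as leaving group and should persist under these neutral, low-pressure conditions.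

## Compound list

1 | 5-bromo-2-hydroxy-3-methoxybenzaldehyde | COc1cc(Br)cc(C=O)c1O | starting material
2 | 5-bromo-2-hydroxy-3-methoxyphenyl formate (not isolated) | COc1cc(Br)cc(OC=O)c1O | intermediate
3 | 5-bromo-3-methoxybenzene-1,2-diol | COc1cc(Br)cc(O)c1O | intermediate
4 | 1,2-bis(benzyloxy)-5-bromo-3-methoxybenzene | COc1cc(Br)cc(OCc2ccccc2)c1OCc1ccccc1 | intermediate
5 | ethyl (S)-4-chloro-3-hydroxybutanoate | CCOC(=O)C[C@H](O)CCl | starting material
6 | ethyl (S)-3-[(tert-butyldimethylsilyl)oxy]-4-chlorobutanoate | CCOC(=O)C[C@H](O[Si](C)(C)C(C)(C)C)CCl | intermediate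
7 | (S)-3-[(tert-butyldimethylsilyl)oxy]-4-chloro-N-methoxy-N-methylbutanamide | CON(C)C(=O)C[C@H](O[Si](C)(C)C(C)(C)C)CCl | intermediate
8 | [3,4-bis(benzyloxy)-5-methoxyphenyl]lithium (not isolated) | COc1cc([Li])cc(OCc2ccccc2)c1OCc1ccccc1 | intermediate
9 | lithium (3S)-1-[3,4-bis(benzyloxy)-5-methoxyphenyl]-3-[(tert-butyldimethylsilyl)oxy]-4-chloro-1-[methoxy(methyl)amino]butan-1-olate (not isolated) | COc1cc(C(O[Li])(N(C)OC)C[C@H](O[Si](C)(C)C(C)(C)C)CCl)cc(OCc2ccccc2)c1OCc1ccccc1 | intermediate
10 | (S)-1-[3,4-bis(benzyloxy)-5-methoxyphenyl]-3-[(tert-butyldimethylsilyl)oxy]-4-chlorobutan-1-one | COc1cc(C(=O)C[C@H](O[Si](C)(C)C(C)(C)C)CCl)cc(OCc2ccccc2)c1OCc1ccccc1 | intermediate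
11 | (1S,3S)-1-[3,4-bis(benzyloxy)-5-methoxyphenyl]-3-[(tert-butyldimethylsilyl)oxy]-4-chlorobutan-1-ol | COc1cc([C@@H](O)C[C@H](O[Si](C)(C)C(C)(C)C)CCl)cc(OCc2ccccc2)c1OCc1ccccc1 | intermediate
12 | 4-(benzyloxy)benzaldehyde | O=Cc1ccc(OCc2ccccc2)cc1 | starting material
13 | 1-[4-(benzyloxy)phenyl]prop-2-yn-1-ol (racemic) | C#CC(O)c1ccc(OCc2ccccc2)cc1 | intermediate
14 | 1-[4-(benzyloxy)phenyl]prop-2-yn-1-one | C#CC(=O)c1ccc(OCc2ccccc2)cc1 | intermediate
15 | (E)-1-[4-(benzyloxy)phenyl]-3-{[(1S,3S)-1-[3,4-bis(benzyloxy)-5-methoxyphenyl]-3-[(tert-butyldimethylsilyl)oxy]-4-chlorobutyl]oxy}prop-2-en-1-one | COc1cc([C@@H](O/C=C/C(=O)c2ccc(OCc3ccccc3)cc2)C[C@H](O[Si](C)(C)C(C)(C)C)CCl)cc(OCc2ccccc2)c1OCc1ccccc1 | intermediate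
16 | (E)-1-[4-(benzyloxy)phenyl]-3-{[(1S,3S)-1-[3,4-bis(benzyloxy)-5-methoxyphenyl]-3-[(tert-butyldimethylsilyl)oxy]-4-iodobutyl]oxy}prop-2-en-1-one | COc1cc([C@@H](O/C=C/C(=O)c2ccc(OCc3ccccc3)cc2)C[C@H](O[Si](C)(C)C(C)(C)C)CI)cc(OCc2ccccc2)c1OCc1ccccc1 | intermediate
17 | 1-[4-(benzyloxy)phenyl]-2-[(2R,4R,6S)-6-[3,4-bis(benzyloxy)-5-methoxyphenyl]-4-[(tert-butyldimethylsilyl)oxy]oxan-2-yl]ethan-1-one (all-cis) | COc1cc([C@@H]2C[C@H](O[Si](C)(C)C(C)(C)C)C[C@H](CC(=O)c3ccc(OCc4ccccc4)cc3)O2)cc(OCc2ccccc2)c1OCc1ccccc1 | intermediate
18 | 1-[4-(benzyloxy)phenyl]-2-[(2S,4R,6S)-6-[3,4-bis(benzyloxy)-5-methoxyphenyl]-4-[(tert-butyldimethylsilyl)oxy]oxan-2-yl]ethan-1-ol (both C8 epimers) | COc1cc([C@@H]2C[C@H](O[Si](C)(C)C(C)(C)C)C[C@H](CC(O)c3ccc(OCc4ccccc4)cc3)O2)cc(OCc2ccccc2)c1OCc1ccccc1 | intermediate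
19 | 1-[4-(benzyloxy)phenyl]-2-[(2S,4R,6S)-6-[3,4-bis(benzyloxy)-5-methoxyphenyl]-4-[(tert-butyldimethylsilyl)oxy]oxan-2-yl]ethyl acetate (both C8 epimers) | COc1cc([C@@H]2C[C@H](O[Si](C)(C)C(C)(C)C)C[C@H](CC(OC(C)=O)c3ccc(OCc4ccccc4)cc3)O2)cc(OCc2ccccc2)c1OCc1ccccc1 | intermediate
20 | 1-[4-(benzyloxy)phenyl]-2-[(2R,4R,6S)-6-[3,4-bis(benzyloxy)-5-methoxyphenyl]-4-hydroxyoxan-2-yl]ethyl acetate (both C8 epimers) | COc1cc([C@@H]2C[C@H](O)C[C@H](CC(OC(C)=O)c3ccc(OCc4ccccc4)cc3)O2)cc(OCc2ccccc2)c1OCc1ccccc1 | intermediate
21 | (2S,4R,6S)-2-(3,4-dihydroxy-5-methoxyphenyl)-6-[2-(4-hydroxyphenyl)ethyl]oxan-4-ol | COc1cc([C@@H]2C[C@H](O)C[C@H](CCc3ccc(O)cc3)O2)cc(O)c1O | target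

## Step count and least certain steps

Total step count: 15. Longest linear sequence: 11 steps (from 5 through steps 3, 4, 5, 6, 9, 10, 11, 12, 13, 14, 15; the branch from 1 through steps 1, 2, 5, 6, 9–15 is equally long).

**Step 11 (key step).** The most likely failure is hydrogen transfer from the stannane to the C5 radical before ring closure. Specific to the aryl vinyl ketone, the tin radical may also add to the enone (conjugate reduction or hydrostannation), which an acrylate acceptor suffers far less; some loss of cis selectivity at reflux is conceivable. The fallback sets out from 11 and returns at 18, using the ester acceptor for which this cyclisation is best established.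
- Alcohol 11 is added to ethyl propiolate (N-methylmorpholine, CH2Cl2) to give the (E) β-alkoxyacrylate chloride F1.
- NaI in hot 2-butanone gives the β-alkoxyacrylate iodide F2.
- Bu3SnH with AIBN closes the ring to the all-cis tetrahydropyranylacetic ester F3.
- i-Bu2AlH at −78 °C gives the tetrahydropyranylacetaldehyde F4.
- Commercial 4-(benzyloxy)phenylmagnesium bromide adds to it to give carbinol 18, and the route continues with step 13.

**Step 15.** The most likely failure is incomplete hydrogenolysis at C8 once the phenols are free or, on forcing, reductive opening of the cyclic benzylic ether C2–O1. The fallback sets out from 17 and returns at 21, removing the C8 oxygen earlier and without a benzylic leaving group.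
- Ketone 17 is condensed with TsNHNH2 (EtOH, 60 °C) to the tosylhydrazone F5.
- Catecholborane (CHCl3, 0 °C) followed by NaOAc·3H2O (reflux) gives the C8-methylene silyl ether F6.
- Bu4NF gives the tribenzyl ether alcohol F7.
- A brief hydrogenolysis (H2, 10% Pd/C, EtOAc) then only has to cleave three aryl benzyl ethers and gives 21.

**Step 10.** The most likely failure is slow SN2 exchange at the primary carbon next to the silyloxy-bearing C4, so that prolonged heating hydrolyses or degrades the vinylogous ester. The fallback sets out from 10 and returns at 16, exchanging the halide before the enol ether exists.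
- Ketone 10 with NaI in refluxing 2-butanone gives the iodo ketone F8.
- The same oxazaborolidine-catalysed reduction gives the iodo alcohol F9.
- Addition of this alcohol to 14 at 0 °C with N-methylmorpholine, the weakest workable base, gives 16 directly; the low temperature is relied on to keep the transient alkoxide from closing onto the iodide.

**Step 9.** The most likely failure is slow addition of the hindered secondary benzylic alcohol, which leaves the amine-activated ynone to oligomerise, or a second addition to the product. The fallback sets out from 11 and returns at 15, building the acceptor in two stages.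
- The less self-reactive N-methoxy-N-methylprop-2-ynamide F10 is made from propiolic acid, MeNH(OMe)·HCl and a carbodiimide.
- Alcohol 11 adds to it (N-methylmorpholine, CH2Cl2) to give the (E) β-alkoxy Weinreb acrylamide F11.
- 4-(Benzyloxy)phenylmagnesium bromide (THF, 0 °C) converts the amide into aryl ketone 15.

**Step 6.** The most likely failure is incomplete facial selectivity, through uncatalysed background reduction by borane or a mismatched influence of the C4 silyloxy group. The fallback sets out from 10 and returns at 11.
- The ketone is reduced without selectivity (NaBH4, MeOH).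
- The two C2 epimers, being diastereomers, are separated by chromatography.
- The unwanted (1R,3S) alcohol F12 is oxidised back to 10 with MnO2 and recycled.

## Further compounds

F1 | step 11 | ethyl (E)-3-{[(1S,3S)-1-[3,4-bis(benzyloxy)-5-methoxyphenyl]-3-[(tert-butyldimethylsilyl)oxy]-4-chlorobutyl]oxy}prop-2-enoate | COc1cc([C@@H](O/C=C/C(=O)OCC)C[C@H](O[Si](C)(C)C(C)(C)C)CCl)cc(OCc2ccccc2)c1OCc1ccccc1
F2 | step 11 | ethyl (E)-3-{[(1S,3S)-1-[3,4-bis(benzyloxy)-5-methoxyphenyl]-3-[(tert-butyldimethylsilyl)oxy]-4-iodobutyl]oxy}prop-2-enoate | COc1cc([C@@H](O/C=C/C(=O)OCC)C[C@H](O[Si](C)(C)C(C)(C)C)CI)cc(OCc2ccccc2)c1OCc1ccccc1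
F3 | step 11 | ethyl 2-[(2R,4R,6S)-6-[3,4-bis(benzyloxy)-5-methoxyphenyl]-4-[(tert-butyldimethylsilyl)oxy]oxan-2-yl]acetate (all-cis) | COc1cc([C@@H]2C[C@H](O[Si](C)(C)C(C)(C)C)C[C@H](CC(=O)OCC)O2)cc(OCc2ccccc2)c1OCc1ccccc1
F4 | step 11 | 2-[(2R,4R,6S)-6-[3,4-bis(benzyloxy)-5-methoxyphenyl]-4-[(tert-butyldimethylsilyl)oxy]oxan-2-yl]acetaldehyde (all-cis) | COc1cc([C@@H]2C[C@H](O[Si](C)(C)C(C)(C)C)C[C@H](CC=O)O2)cc(OCc2ccccc2)c1OCc1ccccc1
F5 | step 15 | N'-{1-[4-(benzyloxy)phenyl]-2-[(2S,4R,6S)-6-[3,4-bis(benzyloxy)-5-methoxyphenyl]-4-[(tert-butyldimethylsilyl)oxy]oxan-2-yl]ethylidene}-4-methylbenzenesulfonohydrazide | COc1cc([C@@H]2C[C@H](O[Si](C)(C)C(C)(C)C)C[C@H](CC(=NNS(=O)(=O)c3ccc(C)cc3)c3ccc(OCc4ccccc4)cc3)O2)cc(OCc2ccccc2)c1OCc1ccccc1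
F6 | step 15 | tert-butyl{[(2S,4R,6S)-2-[3,4-bis(benzyloxy)-5-methoxyphenyl]-6-{2-[4-(benzyloxy)phenyl]ethyl}oxan-4-yl]oxy}dimethylsilane | COc1cc([C@@H]2C[C@H](O[Si](C)(C)C(C)(C)C)C[C@H](CCc3ccc(OCc4ccccc4)cc3)O2)cc(OCc2ccccc2)c1OCc1ccccc1
F7 | step 15 | (2S,4R,6S)-2-[3,4-bis(benzyloxy)-5-methoxyphenyl]-6-{2-[4-(benzyloxy)phenyl]ethyl}oxan-4-ol | COc1cc([C@@H]2C[C@H](O)C[C@H](CCc3ccc(OCc4ccccc4)cc3)O2)cc(OCc2ccccc2)c1OCc1ccccc1
F8 | step 10 | (S)-1-[3,4-bis(benzyloxy)-5-methoxyphenyl]-3-[(tert-butyldimethylsilyl)oxy]-4-iodobutan-1-one | COc1cc(C(=O)C[C@H](O[Si](C)(C)C(C)(C)C)CI)cc(OCc2ccccc2)c1OCc1ccccc1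
F9 | step 10 | (1S,3S)-1-[3,4-bis(benzyloxy)-5-methoxyphenyl]-3-[(tert-butyldimethylsilyl)oxy]-4-iodobutan-1-ol | COc1cc([C@@H](O)C[C@H](O[Si](C)(C)C(C)(C)C)CI)cc(OCc2ccccc2)c1OCc1ccccc1
F10 | step 9 | N-methoxy-N-methylprop-2-ynamide | C#CC(=O)N(C)OC
F11 | step 9 | (E)-3-{[(1S,3S)-1-[3,4-bis(benzyloxy)-5-methoxyphenyl]-3-[(tert-butyldimethylsilyl)oxy]-4-chlorobutyl]oxy}-N-methoxy-N-methylprop-2-enamide | COc1cc([C@@H](O/C=C/C(=O)N(C)OC)C[C@H](O[Si](C)(C)C(C)(C)C)CCl)cc(OCc2ccccc2)c1OCc1ccccc1
F12 | step 6 | (1R,3S)-1-[3,4-bis(benzyloxy)-5-methoxyphenyl]-3-[(tert-butyldimethylsilyl)oxy]-4-chlorobutan-1-ol | COc1cc([C@H](O)C[C@H](O[Si](C)(C)C(C)(C)C)CCl)cc(OCc2ccccc2)c1OCc1ccccc1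
A1 | alternative 1 | (1S)-1-[3,4-bis(benzyloxy)-5-methoxyphenyl]-2-{2-[(2S)-4-[4-(benzyloxy)phenyl]-2-[(tert-butyldimethylsilyl)oxy]butyl]-1,3-dithian-2-yl}ethan-1-ol | COc1cc([C@@H](O)CC2(SCCCS2)C[C@@H](O[Si](C)(C)C(C)(C)C)CCc2ccc(OCc3ccccc3)cc2)cc(OCc2ccccc2)c1OCc1ccccc1
A2 | alternative 1 | (S)-2-{2-[4-(benzyloxy)phenyl]ethyl}oxirane | C1[C@@H](O1)CCc1ccc(OCc2ccccc2)cc1
A3 | alternative 1 | (R)-2-[3,4-bis(benzyloxy)-5-methoxyphenyl]oxirane | COc1cc([C@@H]2CO2)cc(OCc2ccccc2)c1OCc1ccccc1
A4 | alternative 1 | 2-(tert-butyldimethylsilyl)-1,3-dithiane | CC(C)(C)[Si](C)(C)C1SCCCS1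
A5 | alternative 2 | (3S,5S)-1-[3-(benzyloxy)-4-hydroxy-5-methoxyphenyl]-7-[4-(benzyloxy)phenyl]heptane-3,5-diol | COc1cc(CC[C@H](O)C[C@@H](O)CCc2ccc(OCc3ccccc3)cc2)cc(OCc2ccccc2)c1O
A6 | alternative 2 | (2S,4R,6S)-2-[3-(benzyloxy)-4-hydroxy-5-methoxyphenyl]-6-{2-[4-(benzyloxy)phenyl]ethyl}oxan-4-ol | COc1cc([C@@H]2C[C@H](O)C[C@H](CCc3ccc(OCc4ccccc4)cc3)O2)cc(OCc2ccccc2)c1O
A7 | alternative 3 | (2S,6S)-2-[3,4-bis(benzyloxy)-5-methoxyphenyl]-6-{2-[4-(benzyloxy)phenyl]ethyl}-4-methylidene-1,3-dioxane (cis) | COc1cc([C@@H]2OC(=C)C[C@H](CCc3ccc(OCc4ccccc4)cc3)O2)cc(OCc2ccccc2)c1OCc1ccccc1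
A8 | alternative 3 | (2S,6S)-2-[3,4-bis(benzyloxy)-5-methoxyphenyl]-6-{2-[4-(benzyloxy)phenyl]ethyl}oxan-4-one (cis) | COc1cc([C@@H]2CC(=O)C[C@H](CCc3ccc(OCc4ccccc4)cc3)O2)cc(OCc2ccccc2)c1OCc1ccccc1
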